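**The link yield of the green flask**

| setting | green | blue | flask |
|---|---|---|---|
| first end groups | 0.15 M | 0.22 M | 0.15 M |
| second end groups | 0.95 equiv | 0.95 equiv | 0.950 equiv |
| protic impurity | 0.045 M | 0.045 M | 0.0450 M |
| temperature | 50 °C | 56 °C | 50 °C |
| remark | the very flask that is asked about, followed so far | run made earlier |  |
| time |  |  | 8.0 d |

- green (time / h: links / %): 8.00: 30.9; 20.0: 34.3; 40.0: 34.4; 60.0: 35.9; 96.0: 35.5; 120: 34.8
- blue (time / h: links / %): 2.50: 29.4; 4.00: 34.5; 6.00: 37.4; 10.0: 38.9; 15.0: 38.6; 30.0: 38.0

(each reading ± 0.5 percentage points)

- east: change nothing and wait 8.0 d more
- south: at 8.0 d raise the temperature by 15 K, then wait 8.0 d
- north-east: at 8.0 d add second end groups, 50.0 % of the amount charged, then wait 8.0 d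
- west: at 8.0 d take out 90 % of the links then present, then wait 8.0 d

- links that was removed still counts
- additions bring no volume worth counting

- links, in percent of the first end groups first charged, at 8.0 d
- which option adds most links ("none" when 2 percentage points or less is all one gets) (east / south / north-east / west / none)
- links present, with what was taken out counted in, in percent of the first end groups first charged, after east
- links present, with what was taken out counted in, in percent of the first end groups first charged, after west

1. Links in the green flask stop rising: from 20.0 h on, the readings average 35.0 %, and we read no trend in them against a scatter of 0.5 percentage points. We read this stop as the end of the second end groups, the limiting reagent at 0.950 equiv. Links at the stop, divided by the equivalents of second end groups charged, give 0.368; we call this the link yield. The blue run reads 0.405, so the yield belongs to its flask and is no constant.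

2. East: the green flask reaches 8.0 d long after 20.0 h, so we reckon links stay near 35.0 %, now and after waiting.

3. South: on our reading, links in the green flask stopped with the second end groups, and heat brings in no new ones, so we expect no gain.

4. West: on our reading, taking links out of the green flask gives back no second end groups, so no new links form, and the total, with what was removed counted in, stays near 35.0 %.

5. North-east: new second end groups need first end groups as partners. In the green flask, those left lie between 5.00 %, if the protic impurity took no second end groups, and 35.0 %, if it took its whole charge. The addition of 0.475 equiv exceeds even the upper figure, so we reckon that first end groups then set the limit. Link yield times that remainder gives a gain between 1.8 points and 13 points. We commit to north-east.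

6. The forecast differs from us: 34 % now, 32.5 % after east, 47.5 % after west, and west as best, with the caution "This rests on the equilibrium reading".

7. The green flask gives 34.6 % now, 34.6 % after east and 34.6 % after west, and north-east is best, adding 5.8 points.

    first end groups + second end groups → links (k = 0.769 M⁻¹ h⁻¹, Ea = 65.0 kJ mol⁻¹)
    first end groups + second end groups → rings, rate k2*[first end groups] as long as [second end groups] is above zero (k = 0.0659 h⁻¹, Ea = 96.0 kJ mol⁻¹)
    second end groups + protic impurity → quenched reagent (k = 0.538 M⁻¹ h⁻¹, Ea = 69.0 kJ mol⁻¹)
    (constants at 50 °C)

At 192 h the green flask holds 0 % of its second end groups and 15.1 % of its first end groups, a remainder inside our bracket. Link yield times that remainder gives 5.6 points, against the 5.8 points that north-east brings. The lower end of our bracket, 1.8 points, supposed that the protic impurity took no second end groups. In the run without the path from second end groups and protic impurity to quenched reagent, the gain from north-east falls from 5.8 points to 2.2 points.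

The readings were computed on assumed constants.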